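**Retrosynthetic overview**
- The coumarin is attached last: the C1–C3' bond comes from a C1 oxocarbenium ion of the iridoid acetal and 4-hydroxy-5-methylcoumarin, followed by desilylation of the side-chain hydroxyl.
- The C3–acyl bond comes from the C3-lithiated enol ether (a masked acyl anion) of silylated nepetalactol and the Weinreb amide of O-silylated (R)-2-hydroxy-3-methylbutanoic acid.
- The dihydropyran ring (C1, O2, C3, C4, C4a, C7a) closes by enol-hemiacetalisation of the iridodial dialdehyde, itself made from the cyclopentane ester by ester reduction, hydroboration and double oxidation.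
- The strategy rests on the trisubstituted cyclopentane ring (C4a, C5, C6, C7, C7a): C7 (methyl), C7a (bearing C1) and C4a (bearing C4) are C2, C6 and C5 of trans-dihydrocarvone. The ketone carbon becomes C1 and the isopropenyl group supplies C4, its methyl and C3. The ring is made by photochemical Wolff contraction of 6-diazo-trans-dihydrocarvone from (S)-carvone.
- Ring order: cyclopentane first (by contraction), dihydropyran second, intact coumarin appended third.

Key step: step 4

Remark: atoms are numbered as in the target's cyclopenta[c]pyran (C1, O2, C3, C4, C4a, C5, C6, C7, C7a). C1 of 10, 11 and 16 is drawn as the expected major anomer; either anomer serves, because C1 is ionised in step 13.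

Step 1
Reactants: 1 (S)-carvone
Product: 2 (2S,5S)-2-methyl-5-(prop-1-en-2-yl)cyclohexan-1-one (trans-dihydrocarvone)
Conditions: LiBH(s-Bu)3, THF, −78 °C; H2O; then NaOMe (cat.), MeOH, rt
Reagents that add atoms: none
Why: Conjugate hydride reduction of the β-unsubstituted enone leaves the isopropenyl group untouched, and base equilibration of the enolisable C2 centre should favour the diequatorial trans isomer, so C2 is set under thermodynamic control relative to the chiral-pool centre C5 (the minor cis epimer is removed by chromatography and can be re-equilibrated).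

Step 2
Reactants: 2 trans-dihydrocarvone
Product: 3 (2Z,3R,6S)-2-(hydroxymethylidene)-6-methyl-3-(prop-1-en-2-yl)cyclohexan-1-one
Conditions: NaH, HCO2Et, EtOH (cat.), THF, 0 °C → rt; then aq. HCl
Reagents that add atoms: ethyl formate, CCOC=O
Why: Claisen formylation under equilibrating conditions occurs only at the CH2 α-carbon (C6 of dihydrocarvone), because only that regioisomer is drained as its stabilised β-ketoaldehyde enolate; no stereocentre is created.

Step 3
Reactants: 3 hydroxymethylidene ketone
Product: 4 (3R,6S)-2-diazo-6-methyl-3-(prop-1-en-2-yl)cyclohexan-1-one (6-diazo-trans-dihydrocarvone)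
Conditions: MsN3, Et3N, MeCN, 0 °C → rt
Reagents that add atoms: methanesulfonyl azide, CS(=O)(=O)N=[N+]=[N-]
Why: Regitz deformylative diazo transfer: the enolate attacks the sulfonyl azide and the adduct fragments with loss of N-formylmethanesulfonamide, which places the diazo group on the former CH2 carbon without touching the two stereocentres.

Step 4
Reactants: 4 6-diazo-trans-dihydrocarvone
Product: 6 methyl (1R,2S,5S)-5-methyl-2-(prop-1-en-2-yl)cyclopentane-1-carboxylate, via cyclopentylidene ketene 5 (not isolated)
Conditions: hν (medium-pressure Hg lamp, Pyrex, λ > 300 nm), MeOH, 0 °C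
Reagents that add atoms: methanol, CO
Why: Irradiation expels N2 from 4 and the methyl-bearing ring carbon (C2 of dihydrocarvone, the only carbon that can migrate because the diazo group sits on the former CH2 carbon) shifts from the carbonyl carbon to the carbene carbon in concert with nitrogen loss, the s-cis geometry enforced by the ring favouring this Wolff rearrangement over carbene 1,2-hydride shift or O–H insertion. The closest known reaction type is the photochemical Wolff ring contraction of cyclic 2-diazoketones made by deformylative diazo transfer, which turns 2-diazocyclohexanones into cyclopentanecarboxylates. The cyclopentane (C4a, C5, C6, C7, C7a) is therefore closed by a 1,2-alkyl shift that forms C7–C7a as the old acyl–C7 bond breaks, a ring contraction and not a cyclisation, and the extruded carbonyl carbon becomes C1 in ketene 5, which methanol traps. The migrating carbon C7 moves with retention, so the trans relationship between the C7 methyl group and the isopropenyl group on C4a is carried over from dihydrocarvone. The one new stereocentre, C7a, is set when the ester enol formed from 5 and methanol is protonated on the ring face opposite the bulkier isopropenyl group, which should place CO2Me cis to isopropenyl and trans to methyl. The step needs regioselective migration, secured by the position of the diazo group, and this facial selectivity, which rests on the size difference between isopropenyl and methyl; a minor C7a epimer would be separated at this stage.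

Step 5
Reactants: 6 cyclopentane methyl ester
Product: 7 [(1R,2S,5S)-5-methyl-2-(prop-1-en-2-yl)cyclopentyl]methanol
Conditions: LiAlH4, Et2O, 0 °C; then H2O, aq. NaOH
Reagents that add atoms: none
Why: LiAlH4 reduction of the ester to the primary alcohol leaves the 1,1-disubstituted alkene untouched and removes the carbonyl next to C7a, so that centre cannot epimerise in the following step.

Step 6
Reactants: 7 cyclopentylmethanol
Product: 8 2-[(1R,2R,3S)-2-(hydroxymethyl)-3-methylcyclopentyl]propan-1-ol (both epimers at C2 of the propanol chain)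
Conditions: BH3·THF, THF, 0 °C → rt; then NaOH, H2O2, 0 °C → rt
Reagents that add atoms: hydrogen peroxide, OO
Why: Anti-Markovnikov hydroboration–oxidation of the 1,1-disubstituted alkene gives the primary alcohol at C3; the new centre at C4 forms as a mixture, which is harmless because C4 becomes sp2 in step 7.

Step 7
Reactants: 8 diol
Product: 10 (1R,4aS,7S,7aR)-4,7-dimethyl-1,4a,5,6,7,7a-hexahydrocyclopenta[c]pyran-1-ol (cis,trans-nepetalactol), via iridodial dialdehyde 9 (not isolated)
Conditions: (COCl)2, DMSO, CH2Cl2, −78 °C; Et3N, −78 °C → rt; then Et3N (cat.), CH2Cl2, rt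
Reagents that add atoms: none
Why: Swern oxidation activates both primary alcohols before base is added, so the dialdehyde forms without lactol over-oxidation; the C3 aldehyde then enolises and its enol oxygen adds to the C1 aldehyde (6-exo-trig enol-hemiacetalisation, the iridodial–nepetalactol ring-chain tautomerism), which closes the dihydropyran as the cis-fused bicycle, removes the C4 centre and lets the anomeric hydroxyl settle under thermodynamic control.

Step 8
Reactants: 10 nepetalactol
Product: 11 tert-butyl{[(1S,4aS,7S,7aR)-4,7-dimethyl-1,4a,5,6,7,7a-hexahydrocyclopenta[c]pyran-1-yl]oxy}dimethylsilane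
Conditions: TBSCl, imidazole, DMF, 0 °C → rt
Reagents that add atoms: tert-butyldimethylsilyl chloride, CC(C)(C)[Si](C)(C)Cl
Why: Silylation of the hemiacetal hydroxyl under mild base, which spares the acid-sensitive enol ether, traps the closed form as a base-stable silyl acetal and so masks the C1 aldehyde for the organolithium step.

Step 9
Reactants: 12 (R)-2-hydroxy-3-methylbutanoic acid
Product: 13 (2R)-2-hydroxy-N-methoxy-N,3-dimethylbutanamide
Conditions: MeNHOMe·HCl, EDC·HCl, HOBt (cat.), N-methylmorpholine, CH2Cl2, 0 °C → rt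
Reagents that add atoms: N,O-dimethylhydroxylamine hydrochloride, CNOC.Cl
Why: Carbodiimide/HOBt amidation of the α-hydroxy acid gives the Weinreb amide without breaking any bond at the stereocentre.

Step 10
Reactants: 13 hydroxy Weinreb amide
Product: 14 (2R)-2-[(tert-butyldimethylsilyl)oxy]-N-methoxy-N,3-dimethylbutanamide
Conditions: TBSOTf, 2,6-lutidine, CH2Cl2, 0 °C
Reagents that add atoms: tert-butyldimethylsilyl trifluoromethanesulfonate, CC(C)(C)[Si](C)(C)OS(=O)(=O)C(F)(F)F
Why: Silyl triflate/lutidine silylation protects the hindered secondary hydroxyl with retention, since the C–O bond is not broken.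

Step 11
Reactants: 11 silyl acetal; 14 silyloxy Weinreb amide
Product: 16 (2R)-2-[(tert-butyldimethylsilyl)oxy]-1-[(1S,4aS,7S,7aR)-1-[(tert-butyldimethylsilyl)oxy]-4,7-dimethyl-1,4a,5,6,7,7a-hexahydrocyclopenta[c]pyran-3-yl]-3-methylbutan-1-one, via C3-lithio enol ether 15 (not isolated)
Conditions: t-BuLi, THF/pentane, −78 → 0 °C; then 14, −78 → −20 °C; H2O
Reagents that add atoms: none
Why: α-Lithiation of the cyclic enol ether at its only vinylic C–H (C3, acidified and directed by the ring oxygen, as in the lithiation of dihydropyrans and glycals) gives a vinyllithium that acts as a masked acyl anion, and its Weinreb-amide acylation stops at the ketone stage, forming the C3–acyl bond without epimerising the α-silyloxy stereocentre.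

Step 12
Reactants: 17 1-(2-hydroxy-6-methylphenyl)ethan-1-one (2'-hydroxy-6'-methylacetophenone)
Product: 18 4-hydroxy-5-methyl-2H-chromen-2-one
Conditions: NaH, (EtO)2CO, toluene, 110 °C; then aq. HCl
Reagents that add atoms: diethyl carbonate, CCOC(=O)OCC
Why: Claisen-type C-acylation of the ketone enolate by diethyl carbonate followed by lactonisation onto the phenoxide is the standard construction of 4-hydroxycoumarins from 2-hydroxyacetophenones.

Step 13
Reactants: 16 bis-silylated acyl enol ether acetal; 18 4-hydroxy-5-methylcoumarin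
Product: 19 3-[(1R,4aS,7S,7aR)-3-{(2R)-2-[(tert-butyldimethylsilyl)oxy]-3-methylbutanoyl}-4,7-dimethyl-1,4a,5,6,7,7a-hexahydrocyclopenta[c]pyran-1-yl]-4-hydroxy-5-methyl-2H-chromen-2-one
Conditions: TsOH·H2O (10 mol %), MeCN, 0 °C → rt
Reagents that add atoms: none
Why: Acid ionises the anomeric silyloxy group to a cyclic oxocarbenium ion that is captured at C3 of the 4-hydroxycoumarin (Friedel–Crafts-type C-alkylation as in acid-mediated C-glycosylation, with reversible O-alkylation funnelling to the C-adduct); the nucleophile should enter on the convex face of the cis-fused bicycle, anti to the C7a–C7 bond, giving the 1R epimer, which is also the one expected under the reversible conditions.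

Step 14
Reactants: 19 silyl-protected target
Product: 20 4-hydroxy-3-{(1R,4aS,7S,7aR)-3-[(2R)-2-hydroxy-3-methylbutanoyl]-4,7-dimethyl-1,4a,5,6,7,7a-hexahydrocyclopenta[c]pyran-1-yl}-5-methyl-2H-chromen-2-one (CNP0214255.1)
Conditions: HF·pyridine, THF/pyridine, 0 °C → rt
Reagents that add atoms: none
Why: Fluoride cleavage of the secondary TBS ether under buffered, weakly acidic conditions frees the α-hydroxy ketone without base-induced α-ketol rearrangement or epimerisation and leaves the C1 centre and the coumarin untouched.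

**Compound list**
1 | (S)-carvone | CC1=CC[C@@H](CC1=O)C(C)=C | starting material
2 | (2S,5S)-2-methyl-5-(prop-1-en-2-yl)cyclohexan-1-one | O=C1C[C@@H](C(C)=C)CC[C@@H]1C | intermediate
3 | (2Z,3R,6S)-2-(hydroxymethylidene)-6-methyl-3-(prop-1-en-2-yl)cyclohexan-1-one | O=C1/C(=C\O)[C@@H](C(C)=C)CC[C@@H]1C | intermediate
4 | (3R,6S)-2-diazo-6-methyl-3-(prop-1-en-2-yl)cyclohexan-1-one | O=C1C(=[N+]=[N-])[C@@H](C(C)=C)CC[C@@H]1C | intermediate
5 | [(2S,5R)-2-methyl-5-(prop-1-en-2-yl)cyclopentylidene]methanone (ketene) | O=C=C1[C@@H](C(C)=C)CC[C@@H]1C | intermediate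
6 | methyl (1R,2S,5S)-5-methyl-2-(prop-1-en-2-yl)cyclopentane-1-carboxylate | COC(=O)[C@H]1[C@@H](C(C)=C)CC[C@@H]1C | intermediate
7 | [(1R,2S,5S)-5-methyl-2-(prop-1-en-2-yl)cyclopentyl]methanol | OC[C@H]1[C@@H](C(C)=C)CC[C@@H]1C | intermediate
8 | 2-[(1R,2R,3S)-2-(hydroxymethyl)-3-methylcyclopentyl]propan-1-ol (epimers at the propanol C2) | OC[C@H]1[C@@H](C(C)CO)CC[C@@H]1C | intermediate
9 | (1R,2S,5R)-2-methyl-5-(1-oxopropan-2-yl)cyclopentane-1-carbaldehyde (iridodial) | O=C[C@H]1[C@@H](C(C)C=O)CC[C@@H]1C | intermediate
10 | (1R,4aS,7S,7aR)-4,7-dimethyl-1,4a,5,6,7,7a-hexahydrocyclopenta[c]pyran-1-ol | CC1=CO[C@@H](O)[C@H]2[C@@H]1CC[C@@H]2C | intermediate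
11 | tert-butyl{[(1S,4aS,7S,7aR)-4,7-dimethyl-1,4a,5,6,7,7a-hexahydrocyclopenta[c]pyran-1-yl]oxy}dimethylsilane | CC1=CO[C@@H](O[Si](C)(C)C(C)(C)C)[C@H]2[C@@H]1CC[C@@H]2C | intermediate
12 | (R)-2-hydroxy-3-methylbutanoic acid | CC(C)[C@@H](O)C(=O)O | starting material
13 | (2R)-2-hydroxy-N-methoxy-N,3-dimethylbutanamide | CC(C)[C@@H](O)C(=O)N(C)OC | intermediate
14 | (2R)-2-[(tert-butyldimethylsilyl)oxy]-N-methoxy-N,3-dimethylbutanamide | CC(C)[C@@H](O[Si](C)(C)C(C)(C)C)C(=O)N(C)OC | intermediate
15 | C3-lithio derivative of 11 | CC1=C([Li])O[C@@H](O[Si](C)(C)C(C)(C)C)[C@H]2[C@@H]1CC[C@@H]2C | intermediate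
16 | (2R)-2-[(tert-butyldimethylsilyl)oxy]-1-[(1S,4aS,7S,7aR)-1-[(tert-butyldimethylsilyl)oxy]-4,7-dimethyl-1,4a,5,6,7,7a-hexahydrocyclopenta[c]pyran-3-yl]-3-methylbutan-1-one | CC1=C(C(=O)[C@H](O[Si](C)(C)C(C)(C)C)C(C)C)O[C@@H](O[Si](C)(C)C(C)(C)C)[C@H]2[C@@H]1CC[C@@H]2C | intermediate
17 | 1-(2-hydroxy-6-methylphenyl)ethan-1-one | CC(=O)c1c(C)cccc1O | starting material
18 | 4-hydroxy-5-methyl-2H-chromen-2-one | Cc1cccc2oc(=O)cc(O)c12 | intermediate
19 | 3-[(1R,4aS,7S,7aR)-3-{(2R)-2-[(tert-butyldimethylsilyl)oxy]-3-methylbutanoyl}-4,7-dimethyl-1,4a,5,6,7,7a-hexahydrocyclopenta[c]pyran-1-yl]-4-hydroxy-5-methyl-2H-chromen-2-one | CC1=C(C(=O)[C@H](O[Si](C)(C)C(C)(C)C)C(C)C)O[C@@H](c2c(O)c3c(C)cccc3oc2=O)[C@H]2[C@@H]1CC[C@@H]2C | intermediate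
20 | 4-hydroxy-3-{(1R,4aS,7S,7aR)-3-[(2R)-2-hydroxy-3-methylbutanoyl]-4,7-dimethyl-1,4a,5,6,7,7a-hexahydrocyclopenta[c]pyran-1-yl}-5-methyl-2H-chromen-2-one | CC1=C(C(=O)[C@H](O)C(C)C)O[C@@H](c2c(O)c3c(C)cccc3oc2=O)[C@H]2[C@@H]1CC[C@@H]2C | target

Total step count: 14. Longest linear sequence: 11 steps (steps 1–8, 11, 13, 14, from 1 to 20).

**Steps most likely to fail**

1. Step 11 (C3 lithiation and acylation). The base may deprotonate the allylic C4 methyl group or fragment the anomeric silyl acetal instead of metalating C3, and the hindered vinyllithium may add only slowly to the branched amide. The fallback sets out from 6 and comes back at 19; it installs the acyl unit in the open chain by dithiane umpolung instead of enol-ether metalation. Hydroboration–oxidation of 6 (9-BBN, THF; NaBO3·4H2O) should give the hydroxy ester F1, Dess–Martin oxidation the aldehyde ester F2, 1,3-propanedithiol with BF3·OEt2 the dithiane ester F3, and LiAlH4 the dithiane alcohol F4. Separately, i-Bu2AlH reduction of 14 at −78 °C gives (2R)-2-[(tert-butyldimethylsilyl)oxy]-3-methylbutanal F5. The alkoxide/dithianyl dianion of F4 (t-BuLi, THF/HMPA, −78 °C) is added to F5 to give the dithiane diol F6 as carbinol epimers. Swern oxidation converts both carbinols and gives the keto aldehyde dithiane F7. Dithiane hydrolysis (MeI, CaCO3, aq. MeCN) unveils the 1,2-diketone, which closes through its C3 enol onto the C1 aldehyde to the lactol F8. F8 and 18 with catalytic TsOH in MeCN then give 19.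

2. Step 4 (Wolff ring contraction). Protonation of the ketene-derived ester enol may show poor facial selectivity, so that 6 is obtained together with its C7a epimer. The fallback sets out from 6, used as that epimeric mixture, and comes back at 10; it replaces kinetic protonation by thermodynamic control in the cis-fused enol lactone. Hydroboration–oxidation (9-BBN; NaBO3·4H2O) gives the hydroxy esters F9 and Dess–Martin oxidation the aldehyde esters F10. LiOH in aqueous THF gives the nepetalic acids F11. Enol-lactonisation (Ac2O, NaOAc, heat) followed by equilibration of the α-carbonyl centre C7a with K2CO3 in refluxing xylene should converge on the more stable cis-fused (4aS,7S,7aR)-nepetalactone F12. Reduction with i-Bu2AlH at −78 °C gives nepetalactol 10.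

3. Step 13 (coumarin coupling). Ionisation of the electron-poor silyl acetal may be sluggish, O-alkylation of the coumarin may compete with C-alkylation, and facial control at C1 may be eroded. The fallback sets out from 16 and comes back at 20; it replaces the oxocarbenium alkylation by a condensation cascade. HF·pyridine removes both silyl groups and gives the hydroxy lactol F13. With ethylenediammonium diacetate in CH2Cl2/MeOH at rt, the ring-opened aldehyde tautomer of F13 undergoes Knoevenagel condensation with 18 to the alkylidene chromanedione F14. Intramolecular oxa-Michael addition of the diketone enol closes the pyran on the less hindered face and delivers 20 directly.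

**Further compounds**
F1 | step 11 | methyl (1R,2R,5S)-2-(1-hydroxypropan-2-yl)-5-methylcyclopentane-1-carboxylate | COC(=O)[C@H]1[C@@H](C(C)CO)CC[C@@H]1C
F2 | step 11 | methyl (1R,2R,5S)-5-methyl-2-(1-oxopropan-2-yl)cyclopentane-1-carboxylate | COC(=O)[C@H]1[C@@H](C(C)C=O)CC[C@@H]1C
F3 | step 11 | methyl (1R,2S,5S)-2-[1-(1,3-dithian-2-yl)ethyl]-5-methylcyclopentane-1-carboxylate | COC(=O)[C@H]1[C@@H](C(C)C2SCCCS2)CC[C@@H]1C
F4 | step 11 | {(1R,2S,5S)-2-[1-(1,3-dithian-2-yl)ethyl]-5-methylcyclopentyl}methanol | OC[C@H]1[C@@H](C(C)C2SCCCS2)CC[C@@H]1C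
F5 | step 11 | (2R)-2-[(tert-butyldimethylsilyl)oxy]-3-methylbutanal | CC(C)[C@@H](O[Si](C)(C)C(C)(C)C)C=O
F6 | step 11 | dithiane diol (adduct of F4 and F5, carbinol epimers) | OC[C@H]1[C@@H](C(C)C2(C(O)[C@H](O[Si](C)(C)C(C)(C)C)C(C)C)SCCCS2)CC[C@@H]1C
F7 | step 11 | keto aldehyde dithiane | O=C[C@H]1[C@@H](C(C)C2(C(=O)[C@H](O[Si](C)(C)C(C)(C)C)C(C)C)SCCCS2)CC[C@@H]1C
F8 | step 11 | (2R)-2-[(tert-butyldimethylsilyl)oxy]-1-[(1R,4aS,7S,7aR)-1-hydroxy-4,7-dimethyl-1,4a,5,6,7,7a-hexahydrocyclopenta[c]pyran-3-yl]-3-methylbutan-1-one | CC1=C(C(=O)[C@H](O[Si](C)(C)C(C)(C)C)C(C)C)O[C@@H](O)[C@H]2[C@@H]1CC[C@@H]2C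
F9 | step 4 | methyl (2R,5S)-2-(1-hydroxypropan-2-yl)-5-methylcyclopentane-1-carboxylate (C1 epimers) | COC(=O)C1[C@@H](C(C)CO)CC[C@@H]1C
F10 | step 4 | methyl (2R,5S)-5-methyl-2-(1-oxopropan-2-yl)cyclopentane-1-carboxylate (C1 epimers) | COC(=O)C1[C@@H](C(C)C=O)CC[C@@H]1C
F11 | step 4 | (2R,5S)-5-methyl-2-(1-oxopropan-2-yl)cyclopentane-1-carboxylic acid (nepetalic acids, C1 epimers) | OC(=O)C1[C@@H](C(C)C=O)CC[C@@H]1C
F12 | step 4 | (4aS,7S,7aR)-4,7-dimethyl-5,6,7,7a-tetrahydrocyclopenta[c]pyran-1(4aH)-one (cis,trans-nepetalactone) | CC1=COC(=O)[C@H]2[C@@H]1CC[C@@H]2C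
F13 | step 13 | (2R)-2-hydroxy-1-[(1R,4aS,7S,7aR)-1-hydroxy-4,7-dimethyl-1,4a,5,6,7,7a-hexahydrocyclopenta[c]pyran-3-yl]-3-methylbutan-1-one | CC1=C(C(=O)[C@H](O)C(C)C)O[C@@H](O)[C@H]2[C@@H]1CC[C@@H]2C
F14 | step 13 | 3-alkylidene-5-methylchromane-2,4-dione Knoevenagel adduct of ring-opened F13 | O=C1Oc2cccc(C)c2C(=O)C1=C[C@H]1[C@@H](C(C)C(=O)C(=O)[C@H](O)C(C)C)CC[C@@H]1C
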